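**Retrosynthetic overview** (tetralin locants: ring A aromatic, ring B = C1–C4/C4a/C8a, C1' = side-chain carbinol carbon)
1. Target ⇒ desilylation ⇒ cis-selective hydride reduction at C2 ⇒ anti aldol at C1 of 6,7-dimethoxy-2-tetralone with silyl-protected (E)-4-hydroxycinnamaldehyde.
2. Key disconnection: ring B of the tetralone is opened at C4a–C4 and C3–C2, leading back to (3,4-dimethoxyphenyl)acetyl chloride and ethylene; one Lewis acid operation makes both bonds.
3. Enabling feature: the C2 oxygen sits two carbons from ring A (C8a–C1–C2), so C2 can be an acylium ion. C4a is ortho to that chain, para to the C7 methoxy group and unhindered, so it closes a six-membered ring onto the ethylene-derived C4.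
4. Ring order: ring A is bought; ring B is the only ring formed (step 1). Its ketone then fixes the enolate geometry (C1/C1' anti) and the face of reduction (C2 hydroxyl cis to the side chain).

Key step: step 1

Assumption: the (4S,5S)-phosphoramide of step 4 is taken to steer the enolate onto the Si face of the aldehyde; if a trial run shows the opposite sense, the (4R,5R)-catalyst is used and nothing else changes.

**Step 1**
Reactants: 1 (3,4-dimethoxyphenyl)acetyl chloride; 2 ethylene
Product: 4 6,7-dimethoxy-3,4-dihydronaphthalen-2(1H)-one, via 4-chloro-1-(3,4-dimethoxyphenyl)butan-2-one 3 (not isolated)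
Conditions: AlCl3 (2.2 equiv), ethylene (1 atm, sparged), CH2Cl2, −10 °C to rt; ice/1 M HCl
Reagents that add atoms: none
Why: AlCl3 ionises 1 to an acylium ion that is captured by ethylene (Friedel–Crafts acylation of an alkene), and chloride returns to the primary carbon to give 3, which carries the C2–C3 bond. The same Lewis acid then activates the primary C–Cl bond of 3 for an intramolecular Friedel–Crafts alkylation that forms the C4–C4a bond and closes ring B in a 6-exo-tet mode. The closest known reaction type is the classical ethylene route from arylacetyl chlorides to 2-tetralones. No stereocentre is formed; the step needs ring closure at the ring carbon para to a methoxy group rather than at the hindered carbon between the side chain and the other methoxy group, and it needs uptake of a single ethylene. The first is secured by the para-methoxy activation and the open flank of that carbon, the second by the fast six-membered ring closure and by the deactivation of 4 as its AlCl3 complex.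

**Step 2**
Reactants: 4 6,7-dimethoxy-3,4-dihydronaphthalen-2(1H)-one
Product: 5 [(6,7-dimethoxy-3,4-dihydronaphthalen-2-yl)oxy]trimethylsilane
Conditions: TMSOTf (1.2 equiv), Et3N (1.5 equiv), CH2Cl2, 0 °C; pentane, filtration, no aqueous work-up
Reagents that add atoms: trimethylsilyl trifluoromethanesulfonate, C[Si](C)(C)OS(=O)(=O)C(F)(F)F
Why: Silyl enol ether formation by soft enolisation: the benzylic C1–H is the more acidic α-hydrogen and its enol ether is conjugated with ring A, so the C1=C2 isomer should form.

**Step 3**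
Reactants: 6 (2E)-3-(4-hydroxyphenyl)prop-2-enal
Product: 7 (2E)-3-[4-(tert-butyldimethylsilyloxy)phenyl]prop-2-enal
Conditions: TBSCl (1.1 equiv), imidazole (2 equiv), DMF, rt
Reagents that add atoms: tert-butyldimethylsilyl chloride, CC(C)(C)[Si](C)(C)Cl
Why: Phenol silylation: the aryl silyl ether should survive the chlorosilane, silyl triflate and hydride steps and leave with fluoride at the end.

**Step 4**
Reactants: 5 [(6,7-dimethoxy-3,4-dihydronaphthalen-2-yl)oxy]trimethylsilane; 7 (2E)-3-[4-(tert-butyldimethylsilyloxy)phenyl]prop-2-enal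
Product: 10 (1R)-1-[(1R,2E)-3-[4-(tert-butyldimethylsilyloxy)phenyl]-1-hydroxyprop-2-en-1-yl]-6,7-dimethoxy-3,4-dihydronaphthalen-2(1H)-one, via trichlorosilyl enolate 8 (not isolated), via trichlorosilyl aldolate 9 (not isolated)
Conditions: SiCl4 (2 equiv), Hg(OAc)2 (1 mol %), CH2Cl2, rt, then volatiles removed; (4S,5S)-1,3-dimethyl-4,5-diphenyl-2-(piperidin-1-yl)-1,3,2-diazaphospholidine 2-oxide (10 mol %), 7 added slowly, CH2Cl2, −78 °C; cold sat. aq. NaHCO3
Reagents that add atoms: none
Why: Lewis-base-catalysed aldol addition of a trichlorosilyl enolate: the ring-locked E enolate 8 should react through a closed chair-like transition state at phosphoramide-bound silicon, which sets C1 and C1' anti, while the chiral phosphoramide selects the Si face of the aldehyde (1R,1'R); conjugated aldehydes undergo only 1,2-addition in this reaction class.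

**Step 5**
Reactants: 10 (1R)-1-[(1R,2E)-3-[4-(tert-butyldimethylsilyloxy)phenyl]-1-hydroxyprop-2-en-1-yl]-6,7-dimethoxy-3,4-dihydronaphthalen-2(1H)-one
Product: 11 (1R)-1-[(1R,2E)-3-[4-(tert-butyldimethylsilyloxy)phenyl]-1-(triethylsilyloxy)prop-2-en-1-yl]-6,7-dimethoxy-3,4-dihydronaphthalen-2(1H)-one
Conditions: Et3SiOTf (1.2 equiv), 2,6-lutidine (2 equiv), CH2Cl2, −78 °C
Reagents that add atoms: triethylsilyl trifluoromethanesulfonate, CC[Si](CC)(CC)OS(=O)(=O)C(F)(F)F
Why: O-silylation of the secondary allylic alcohol at low temperature with a hindered base should leave the epimerisable C1–H untouched and block retro-aldol and chelation in the reduction.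

**Step 6**
Reactants: 11 (1R)-1-[(1R,2E)-3-[4-(tert-butyldimethylsilyloxy)phenyl]-1-(triethylsilyloxy)prop-2-en-1-yl]-6,7-dimethoxy-3,4-dihydronaphthalen-2(1H)-one
Product: 12 (1S,2R)-1-[(1R,2E)-3-[4-(tert-butyldimethylsilyloxy)phenyl]-1-(triethylsilyloxy)prop-2-en-1-yl]-6,7-dimethoxy-1,2,3,4-tetrahydronaphthalen-2-ol
Conditions: LiBH(s-Bu)3 (1.5 equiv), THF, −78 °C; then H2O
Reagents that add atoms: none
Why: Ketone reduction with a bulky trialkylborohydride: the C1 side chain should sit pseudo-axial to avoid the peri hydrogen at C8, so hydride adds to C2 from the opposite face and the new hydroxyl ends up cis to the side chain (2R).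

**Step 7**
Reactants: 12 (1S,2R)-1-[(1R,2E)-3-[4-(tert-butyldimethylsilyloxy)phenyl]-1-(triethylsilyloxy)prop-2-en-1-yl]-6,7-dimethoxy-1,2,3,4-tetrahydronaphthalen-2-ol
Product: 13 (1S,2R)-1-[(1R,2E)-1-hydroxy-3-(4-hydroxyphenyl)prop-2-en-1-yl]-6,7-dimethoxy-1,2,3,4-tetrahydronaphthalen-2-ol
Conditions: Bu4NF (2.5 equiv), AcOH (2.5 equiv), THF, 0 °C to rt; chromatography on base-washed silica
Reagents that add atoms: none
Why: Fluoride-mediated cleavage of both silyl ethers; the acetic acid buffer should keep the acid- and base-sensitive 4-hydroxycinnamyl alcohol from ionising, and no stereocentre is touched.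

**Compound list**
1 | (3,4-dimethoxyphenyl)acetyl chloride | COc1ccc(CC(Cl)=O)cc1OC | starting material
2 | ethylene | C=C | starting material
3 | 4-chloro-1-(3,4-dimethoxyphenyl)butan-2-one | COc1ccc(CC(=O)CCCl)cc1OC | intermediate
4 | 6,7-dimethoxy-3,4-dihydronaphthalen-2(1H)-one | COc1cc2c(cc1OC)CC(=O)CC2 | intermediate
5 | [(6,7-dimethoxy-3,4-dihydronaphthalen-2-yl)oxy]trimethylsilane | COc1cc2c(cc1OC)C=C(O[Si](C)(C)C)CC2 | intermediate
6 | (2E)-3-(4-hydroxyphenyl)prop-2-enal | O=C/C=C/c1ccc(O)cc1 | starting material
7 | (2E)-3-[4-(tert-butyldimethylsilyloxy)phenyl]prop-2-enal | O=C/C=C/c1ccc(O[Si](C)(C)C(C)(C)C)cc1 | intermediate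
8 | trichloro[(6,7-dimethoxy-3,4-dihydronaphthalen-2-yl)oxy]silane | COc1cc2c(cc1OC)C=C(O[Si](Cl)(Cl)Cl)CC2 | intermediate
9 | (1R)-1-[(1R,2E)-3-[4-(tert-butyldimethylsilyloxy)phenyl]-1-(trichlorosilyloxy)prop-2-en-1-yl]-6,7-dimethoxy-3,4-dihydronaphthalen-2(1H)-one | COc1cc2c(cc1OC)[C@H]([C@H](O[Si](Cl)(Cl)Cl)/C=C/c1ccc(O[Si](C)(C)C(C)(C)C)cc1)C(=O)CC2 | intermediate
10 | (1R)-1-[(1R,2E)-3-[4-(tert-butyldimethylsilyloxy)phenyl]-1-hydroxyprop-2-en-1-yl]-6,7-dimethoxy-3,4-dihydronaphthalen-2(1H)-one | COc1cc2c(cc1OC)[C@H]([C@H](O)/C=C/c1ccc(O[Si](C)(C)C(C)(C)C)cc1)C(=O)CC2 | intermediate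
11 | (1R)-1-[(1R,2E)-3-[4-(tert-butyldimethylsilyloxy)phenyl]-1-(triethylsilyloxy)prop-2-en-1-yl]-6,7-dimethoxy-3,4-dihydronaphthalen-2(1H)-one | COc1cc2c(cc1OC)[C@H]([C@H](O[Si](CC)(CC)CC)/C=C/c1ccc(O[Si](C)(C)C(C)(C)C)cc1)C(=O)CC2 | intermediate
12 | (1S,2R)-1-[(1R,2E)-3-[4-(tert-butyldimethylsilyloxy)phenyl]-1-(triethylsilyloxy)prop-2-en-1-yl]-6,7-dimethoxy-1,2,3,4-tetrahydronaphthalen-2-ol | COc1cc2c(cc1OC)[C@H]([C@H](O[Si](CC)(CC)CC)/C=C/c1ccc(O[Si](C)(C)C(C)(C)C)cc1)[C@H](O)CC2 | intermediate
13 | (1S,2R)-1-[(1R,2E)-1-hydroxy-3-(4-hydroxyphenyl)prop-2-en-1-yl]-6,7-dimethoxy-1,2,3,4-tetrahydronaphthalen-2-ol | COc1cc2c(cc1OC)[C@H]([C@H](O)/C=C/c1ccc(O)cc1)[C@H](O)CC2 | target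

**Step count and risks**
Total steps: 7. Longest linear sequence: 6 (steps 1, 2, 4, 5, 6, 7); step 3 is a one-step side branch.

Steps most likely to fail:

- **Step 4.** The arene-conjugated enolate may react with eroded facial and anti/syn selectivity if the uncatalysed background addition competes, and the aldol may revert or dehydrate on work-up. The fallback changes the activation from a preformed silicon enolate to enamine catalysis; it sets out from 4 (with 7) and comes back at 10. Ketone 4 and aldehyde 7 are stirred with D-proline (30 mol %) in DMSO at 4 °C. The enamine/carboxylic acid transition state of this direct aldol should give the same anti adduct by attack on the Si face of the aldehyde; no new compound is passed (F0).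

- **Step 1.** The strong Lewis acid may cleave an aryl methyl ether, ethylene may oligomerise or be taken up twice, and some ring closure may occur at the hindered ortho carbon. The fallback replaces the electrophilic capture of ethylene by a nucleophilic vinyl donor and a milder ring closure; it sets out from 1 and comes back at 4. Acid chloride 1 with MeNHOMe·HCl and pyridine in CH2Cl2 gives the Weinreb amide 2-(3,4-dimethoxyphenyl)-N-methoxy-N-methylacetamide F1. CH2=CHMgBr (THF, −78 to 0 °C, cold aq. HCl quench) gives the vinyl ketone 1-(3,4-dimethoxyphenyl)but-3-en-2-one F2. BF3·OEt2 in CH2Cl2 at 0 °C should then close ring B by intramolecular Friedel–Crafts conjugate addition (6-endo-trig, para to the methoxy group) and give 4.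

- **Step 6.** Hydride may add with poor facial selectivity, or the reagent may enolise the ketone toward C1 with loss of the silyloxy group by β-elimination. The fallback uses internal hydride delivery on the unprotected aldol; it sets out from 10 and comes back at 13. Aldol 10 with Me4NBH(OAc)3 in MeCN/AcOH at −30 °C (Evans–Saksena reduction) should give the 1,3-anti diol, which in this ring is the cis alcohol, (1S,2R)-1-[(1R,2E)-3-[4-(tert-butyldimethylsilyloxy)phenyl]-1-hydroxyprop-2-en-1-yl]-6,7-dimethoxy-1,2,3,4-tetrahydronaphthalen-2-ol F3. Bu4NF/AcOH in THF then frees the phenol and gives 13.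

**Further compounds**
F1 | step 1 | 2-(3,4-dimethoxyphenyl)-N-methoxy-N-methylacetamide | COc1ccc(CC(=O)N(C)OC)cc1OC
F2 | step 1 | 1-(3,4-dimethoxyphenyl)but-3-en-2-one | COc1ccc(CC(=O)C=C)cc1OC
F0 | step 4 | none | none
F3 | step 6 | (1S,2R)-1-[(1R,2E)-3-[4-(tert-butyldimethylsilyloxy)phenyl]-1-hydroxyprop-2-en-1-yl]-6,7-dimethoxy-1,2,3,4-tetrahydronaphthalen-2-ol | COc1cc2c(cc1OC)[C@H]([C@H](O)/C=C/c1ccc(O[Si](C)(C)C(C)(C)C)cc1)[C@H](O)CC2
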